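The readings hold no column for activator, so its attack on ring cannot be read as a rate, but the ratio of two steps that both use it can.

| flask | starting material | activator | temperature | remark | time |
|---|---|---|---|---|---|
| spring | 0.060 M | 0.90 equiv | 45 °C | run made earlier |  |
| autumn | 0.060 M | 1.4 equiv | 62 °C | run made earlier |  |
| midnight | 0.090 M | 1.8 equiv | 45 °C | run made earlier |  |
| delta | 0.060 M | 1.80 equiv | 50 °C |  | 12 min |
| gamma | 0.060 M | 1.80 equiv | 75 °C |  | 12 min |

| run | time / min | over-reaction product / % | starting material / % | open dimer / % | activated form / % | ring / % |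
|---|---|---|---|---|---|---|
| spring | 1.50 | 0.1 | 74.7 | 1.5 | 21.2 | 1.9 |
| spring | 3.00 | 0.3 | 60.2 | 5.8 | 28.6 | 3.8 |
| spring | 5.00 | 1.4 | 47.9 | 9.6 | 32.2 | 10.2 |
| spring | 6.00 | 0.5 | 43.3 | 10.7 | 32.3 | 11.5 |
| spring | 8.00 | 1.9 | 37.2 | 14.1 | 31.0 | 16.0 |
| spring | 10.0 | 1.9 | 31.9 | 16.9 | 27.9 | 20.6 |
| spring | 12.0 | 3.1 | 29.2 | 18.9 | 25.1 | 24.1 |
| autumn | 0.833 | 0.9 | 56.8 | 3.8 | 30.3 | 9.0 |
| autumn | 1.50 | 1.9 | 41.6 | 8.7 | 30.1 | 17.8 |
| autumn | 3.00 | 7.8 | 24.1 | 12.6 | 21.1 | 34.2 |
| autumn | 4.00 | 11.0 | 19.5 | 14.2 | 14.5 | 41.4 |
| autumn | 6.00 | 15.3 | 15.3 | 15.2 | 7.2 | 47.1 |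
| midnight | 1.00 | 0.1 | 57.4 | 2.8 | 37.1 | 1.6 |
| midnight | 2.00 | 0.4 | 37.3 | 6.8 | 50.1 | 5.1 |
| midnight | 3.00 | 1.5 | 25.7 | 9.2 | 54.7 | 9.3 |
| midnight | 6.00 | 5.5 | 11.0 | 14.2 | 50.5 | 18.5 |
| midnight | 12.0 | 14.2 | 4.3 | 18.0 | 33.2 | 31.5 |

(standard deviation of a reading: 0.5 percentage points)

- percentages count the starting material that a species holds: one open dimer counts as two

- which of these there is most of at the end, counted by the starting material in it, delta (activated form / ring / over-reaction product / open dimer / starting material)
- which of these there is most of at the end, counted by the starting material in it, gamma (activated form / ring / over-reaction product / open dimer / starting material)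
- amount of the one of these that there is most of at the end, in percent of the starting material charged, delta
- amount of the one of these that there is most of at the end, in percent of the starting material charged, gamma

Delta shares midnight's equivalents of activator but is more dilute, at 0.060 M against 0.090 M, and warmer, at 50 °C against 45 °C. Midnight ends with activated form at 33.2%, ahead of ring at 31.5%. Closure is read as the gain of ring plus over-reaction product per activated form present and per minute:

midnight, 3.00 min to 6.00 min: 0.0837 min⁻¹

autumn, 1.50 min to 3.00 min: 0.581 min⁻¹

Spread evenly over the degrees, that rise makes closure in delta faster than in midnight by a factor of 1.77, so this reckoning puts ring first in delta.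

The selectivity factor s is the rate of over-reaction per unit of ring, divided by the rate of activation per unit of starting material. Taking both steps as first order in activator, activator and time drop out, and fractions of the charge serve. Starting material lost to open dimer is half the gain in that column:

s, midnight = 0.433

s, autumn = 0.479

These readings, from 45 °C and 62 °C, are close, so the midnight value is carried to delta. Over-reaction outruns activation once ring over starting material passes 1/s = 2.31. Midnight's ratio stands at 1.68 at 6.00 min and 7.33 at 12.0 min, so it crosses in between. This reckoning expects delta to end past the crossing too, with over-reaction product near midnight's 0.451 of ring at 12.0 min; that is an estimate, since delta differs from midnight in both concentration and temperature.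

The forecast gives ring at 45% for delta and ring at 42% for gamma, and says of gamma “Ring versus over-reaction is a close call”.

    starting material + activator → activated form (k = 0.0880 L mol⁻¹ s⁻¹, Ea = 49.0 kJ mol⁻¹)
    activated form → ring (k = 0.00250 s⁻¹, Ea = 97.0 kJ mol⁻¹)
    starting material + activated form → open dimer (k = 0.0240 L mol⁻¹ s⁻¹, Ea = 57.0 kJ mol⁻¹)
    2 activator → homo dimer (k = 0.00910 L mol⁻¹ s⁻¹, Ea = 71.0 kJ mol⁻¹)
    activator + ring → over-reaction product (k = 0.0350 L mol⁻¹ s⁻¹, Ea = 57.0 kJ mol⁻¹)
    (constants at 50 °C)

Ring leads in delta at 41.4% and in gamma at 45.3%. Delta's ring over starting material is 1.96 at 6.00 min and 7.46 at 12.0 min, so its crossing falls between them, and s times the end ratio is 3.23. The neighbouring flask, delta with 4.50 equiv of activator, ends with starting material at 0.183%. Its ratio is 174, and s times that is 75.3. In that flask over-reaction product stands at 42.6%, above ring at 31.9%.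

The earlier runs and the new flask come from a simulation for substances that don't exist, and the scatter is random.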